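**Plan**

1. Numbering: dioxolane O1–O2–C3–C4–C5; C3 carries CH3 and the CH2CO2H arm, C5 carries CH3 and the side chain C1'–C10'. The acid is traced back to a CH2CH2OH arm; the ring is then cut at O1–C5 (last bond made) and at O2–C3, leaving HO–OH and a 1,3-dielectrophile: a free tertiary C5 carbinol and a 2-methyloxetane that ties the arm back to C3.
2. Further cuts: the C3 oxetane and the C5 epoxide each go back to a methyl ketone plus sulfoxonium-ylide CH2 (C4 and both arm carbons are ylide methylenes); C3–C4 comes from isopropenyl Grignard opening of the C5 epoxide; C5'=C6' from a Julia–Kocienski olefination.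
3. Forward: (R)-citronellic acid → methyl ketone → C5 epoxide → isopropenyl opening, silylation, double ozonolysis → olefination (chain) → C3 oxetane → desilylation → perhydrolysis of the oxetane (O2–C3) → closure O1–C5 → oxidation of the arm. The 1,2-dioxolane is the last ring formed; the oxetane is a temporary ring opened in step 11.
4. Stereochemistry: C2' from (R)-citronellic acid; the C5 and C3 C–O centres from two catalyst-controlled asymmetric Corey–Chaykovsky methylene transfers (same catalyst enantiomer). Each C–O bond is then exchanged for a peroxide C–O bond with inversion (C3 in step 11, C5 in step 12), which puts the two ring methyl groups cis. The styrene E-alkene comes from building block 7, the C5'=C6' E-alkene from the olefination.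
5. Enabling feature: C3 and C5 are both fully substituted, oxygen-bearing ring carbons in a 1,3-relationship across the C4 methylene, and only C3 carries a functionalised two-carbon arm. The ring therefore maps onto HO–OH plus a stereodefined bis-tertiary 1,3-diol derivative (oxetane at C3, carbinol at C5).

Key step: step 12

Assumption: the (S)-binaphthoxide La/Li catalyst is taken as the enantiomer that transfers CH2 to the ketone face giving the (S)-2-alkyl-2-methyloxirane; if the facial sense is the reverse, the (R)-catalyst is used in steps 2 and 9.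

**Route**

Step 1
Reactants: 1 (3R)-3,7-dimethyloct-6-enoic acid ((R)-citronellic acid)
Product: 2 (4R)-4,8-dimethylnon-7-en-2-one
Conditions: MeLi (2.2 equiv), Et2O, 0 °C → rt; aq. NH4Cl
Reagents that add atoms: methyllithium, C[Li]
Why: Addition of MeLi to a carboxylic acid is the classical one-step route to a methyl ketone (over-addition is held back until the aqueous quench), and the existing stereocentre is remote from the reacting carbon.

Step 2
Reactants: 2 (4R)-4,8-dimethylnon-7-en-2-one
Product: 3 (2S)-2-[(2R)-2,6-dimethylhept-5-en-1-yl]-2-methyloxirane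
Conditions: Me3S(O)I, NaH (ylide, 1.2 equiv); LaLi3[(S)-binaphthoxide]3 (5 mol%), (2,4,6-(MeO)3C6H2)3P=O (5 mol%), 5 Å MS, THF, rt
Reagents that add atoms: trimethylsulfoxonium iodide, C[S+](C)(C)=O.[I-]
Why: Catalytic asymmetric Corey–Chaykovsky epoxidation, in which the chiral La/Li binaphthoxide complex should distinguish the methyl from the CH2-alkyl substituent of the ketone, so that methylene transfer to one carbonyl face sets the quaternary C–O centre (future C5) as (S) under catalyst control.

Step 3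
Reactants: 3 (2S)-2-[(2R)-2,6-dimethylhept-5-en-1-yl]-2-methyloxirane
Product: 4 (4S,6R)-2,4,6,10-tetramethylundeca-1,9-dien-4-ol
Conditions: isopropenylMgBr (2 equiv), CuI (10 mol%), THF, −30 → 0 °C
Reagents that add atoms: isopropenylmagnesium bromide, CC(=C)[Mg]Br
Why: Copper-catalysed Grignard opening of a 2,2-disubstituted epoxide should occur by SN2 attack at the unsubstituted CH2 only, so the tertiary C–O stereocentre passes unchanged into the homoallylic alcohol.

Step 4
Reactants: 4 (4S,6R)-2,4,6,10-tetramethylundeca-1,9-dien-4-ol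
Product: 5 triethyl{[(4S,6R)-2,4,6,10-tetramethylundeca-1,9-dien-4-yl]oxy}silane
Conditions: Et3SiOTf, 2,6-lutidine, CH2Cl2, −78 → 0 °C
Reagents that add atoms: triethylsilyl trifluoromethanesulfonate, CC[Si](CC)(CC)OS(=O)(=O)C(F)(F)F
Why: Silyl triflate/lutidine silylation is the standard way to cap a hindered tertiary alcohol, which should block retro-aldol cleavage once the β-carbonyl group is unveiled.

Step 5
Reactants: 5 triethyl{[(4S,6R)-2,4,6,10-tetramethylundeca-1,9-dien-4-yl]oxy}silane
Product: 6 (4R,6S)-4,6-dimethyl-8-oxo-6-[(triethylsilyl)oxy]nonanal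
Conditions: O3, CH2Cl2, −78 °C; then PPh3, −78 °C → rt
Reagents that add atoms: ozone, [O-][O+]=O
Why: Ozonolysis with reductive work-up should cleave the trisubstituted and the 1,1-disubstituted alkene in one operation, unveiling the aldehyde for chain extension and the methyl ketone for the second methylene transfer without touching a stereocentre.

Step 6
Reactants: 7 (4E)-5-phenylpent-4-en-1-ol
Product: 8 1-phenyl-5-{[(4E)-5-phenylpent-4-en-1-yl]sulfanyl}-1H-tetrazole
Conditions: 1-phenyl-1H-tetrazole-5-thiol, PPh3, DIAD, THF, 0 °C → rt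
Reagents that add atoms: 1-phenyl-1H-tetrazole-5-thiol, Sc1nnnn1-c1ccccc1
Why: Mitsunobu thioetherification of a primary alcohol with the acidic tetrazole thiol is the standard entry to Julia–Kocienski reagents and leaves the (E)-styrene unit intact.

Step 7
Reactants: 8 1-phenyl-5-{[(4E)-5-phenylpent-4-en-1-yl]sulfanyl}-1H-tetrazole
Product: 9 1-phenyl-5-{[(4E)-5-phenylpent-4-en-1-yl]sulfonyl}-1H-tetrazole
Conditions: (NH4)6Mo7O24·4H2O (10 mol%), 30% aq. H2O2, EtOH, 0 °C → rt
Reagents that add atoms: hydrogen peroxide, OO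
Why: Molybdate-catalysed peroxide oxidation should take the sulfide chemoselectively to the sulfone without epoxidising the conjugated alkene.

Step 8
Reactants: 9 1-phenyl-5-{[(4E)-5-phenylpent-4-en-1-yl]sulfonyl}-1H-tetrazole; 6 (4R,6S)-4,6-dimethyl-8-oxo-6-[(triethylsilyl)oxy]nonanal
Product: 11 (4S,6R,9E,13E)-4,6-dimethyl-14-phenyl-4-[(triethylsilyl)oxy]tetradeca-9,13-dien-2-one, via potassium sulfonyl carbanion 10 (not isolated)
Conditions: 9, KN(SiMe3)2, DME, −60 °C; then 6, −60 °C → rt
Reagents that add atoms: none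
Why: Julia–Kocienski olefination, in which the metalated phenyltetrazolyl sulfone should add to the aldehyde much faster than to the hindered methyl ketone and the Smiles rearrangement–elimination sequence should give the new disubstituted alkene with E selectivity (potassium counter-ion in DME).

Step 9
Reactants: 11 (4S,6R,9E,13E)-4,6-dimethyl-14-phenyl-4-[(triethylsilyl)oxy]tetradeca-9,13-dien-2-one
Product: 13 triethyl{[(2S,4R,7E,11E)-2,4-dimethyl-1-[(2R)-2-methyloxetan-2-yl]-12-phenyldodeca-7,11-dien-2-yl]oxy}silane, via epoxide 12 (not isolated)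
Conditions: Me3S(O)I, NaH (ylide, 1.2 equiv), LaLi3[(S)-binaphthoxide]3 (5 mol%), (2,4,6-(MeO)3C6H2)3P=O (5 mol%), 5 Å MS, THF, rt; then more ylide (1.5 equiv) and catalyst (15 mol%), 45 °C, one pot
Reagents that add atoms: trimethylsulfoxonium iodide, C[S+](C)(C)=O.[I-]
Why: One-pot catalytic asymmetric Corey–Chaykovsky epoxidation followed by ylide ring expansion of the 2,2-disubstituted epoxide (SN2 at its CH2, then 4-exo-tet closure) should turn the methyl ketone into the 2-methyl-2-alkyl oxetane; the catalyst again distinguishes methyl from CH2-alkyl, so the quaternary C–O centre (future C3) is set under reagent control and is not touched by the ring expansion.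

Step 10
Reactants: 13 triethyl{[(2S,4R,7E,11E)-2,4-dimethyl-1-[(2R)-2-methyloxetan-2-yl]-12-phenyldodeca-7,11-dien-2-yl]oxy}silane
Product: 14 (2S,4R,7E,11E)-2,4-dimethyl-1-[(2R)-2-methyloxetan-2-yl]-12-phenyldodeca-7,11-dien-2-ol
Conditions: Bu4NF, THF, rt
Reagents that add atoms: none
Why: Fluoride-mediated desilylation should free the tertiary alcohol under non-acidic conditions that leave the oxetane closed.

Step 11
Reactants: 14 (2S,4R,7E,11E)-2,4-dimethyl-1-[(2R)-2-methyloxetan-2-yl]-12-phenyldodeca-7,11-dien-2-ol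
Product: 15 (3S,5S,7R,10E,14E)-3-hydroperoxy-3,5,7-trimethyl-15-phenylpentadeca-10,14-diene-1,5-diol
Conditions: H2O2 (anhydrous, in Et2O, 10 equiv), Me3SiOTf (0.2 equiv), Et2O, −78 °C
Reagents that add atoms: hydrogen peroxide, OO
Why: Lewis-acid-promoted perhydrolysis of a 2,2-disubstituted oxetane, in which hydrogen peroxide attacks the activated ring at its tertiary carbon in a borderline SN2 process with inversion; this should convert the (R)-oxetane carbon into the (S)-hydroperoxide carbon and release the two-carbon arm as a primary alcohol, while the unstrained tertiary carbinol should not ionise at −78 °C.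

Step 12
Reactants: 15 (3S,5S,7R,10E,14E)-3-hydroperoxy-3,5,7-trimethyl-15-phenylpentadeca-10,14-diene-1,5-diol
Product: 16 2-[(3S,5R)-3,5-dimethyl-5-[(2R,5E,9E)-2-methyl-10-phenyldeca-5,9-dien-1-yl]-1,2-dioxolan-3-yl]ethan-1-ol
Conditions: Sc(OTf)3 (10 mol%), 4 Å MS, CH2Cl2, −40 → 0 °C
Reagents that add atoms: none
Why: Proposed new method: the Lewis acid (or the TfOH it releases) activates the tertiary C5 hydroxyl, and the terminal oxygen of the C3 hydroperoxide, held three atoms away, displaces water through a five-membered transition state, so that C–O cleavage is anchimerically assisted and no free, rotating carbocation is needed. The closest known reaction types are the acid-mediated cyclodehydration of tertiary 3-hydroperoxy alcohols to 3,3,5,5-tetrasubstituted 1,2-dioxolanes (stereochemical course not established), the invertive attack of hydroperoxides on tertiary oxetane carbons, and Lewis-acid-catalysed intramolecular substitution of enantioenriched tertiary alcohols by O-nucleophiles with chirality transfer. The 1,2-dioxolane is closed in the 5-exo-tet mode. C5 is the only stereocentre formed: backside attack should invert the (S)-carbinol fixed in step 2 to the (R)-peroxy carbon, while C3 (step 11) and the side-chain methyl centre are spectators. The step needs inversion rather than ionisation and racemisation, closure by the hydroperoxide rather than by the primary hydroxyl (six-membered ether) or the chain alkene, and no Hock-type cleavage; the alpha-effect nucleophile poised for five-membered closure, the catalytic acid, the non-ionising solvent and the low temperature are chosen to secure this.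

Step 13
Reactants: 16 2-[(3S,5R)-3,5-dimethyl-5-[(2R,5E,9E)-2-methyl-10-phenyldeca-5,9-dien-1-yl]-1,2-dioxolan-3-yl]ethan-1-ol
Product: 18 2-[(3R,5R)-3,5-dimethyl-5-[(2R,5E,9E)-2-methyl-10-phenyldeca-5,9-dien-1-yl]-1,2-dioxolan-3-yl]acetic acid, via aldehyde 17 (not isolated)
Conditions: TEMPO (20 mol%), PhI(OAc)2 (2.2 equiv), MeCN/pH 7 phosphate buffer, rt
Reagents that add atoms: water, O
Why: Oxoammonium-mediated oxidation should take the primary alcohol through the aldehyde hydrate to the carboxylic acid under near-neutral conditions that the dialkyl peroxide, the alkene and the styrene tolerate; C3 changes its descriptor from S to R only because the arm gains CIP priority.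

**Compound list**

1 | (3R)-3,7-dimethyloct-6-enoic acid | C[C@H](CCC=C(C)C)CC(=O)O | starting material
2 | (4R)-4,8-dimethylnon-7-en-2-one | C[C@H](CCC=C(C)C)CC(C)=O | intermediate
3 | (2S)-2-[(2R)-2,6-dimethylhept-5-en-1-yl]-2-methyloxirane | C[C@H](CCC=C(C)C)C[C@@]1(C)CO1 | intermediate
4 | (4S,6R)-2,4,6,10-tetramethylundeca-1,9-dien-4-ol | C[C@H](CCC=C(C)C)C[C@@](O)(C)CC(C)=C | intermediate
5 | triethyl{[(4S,6R)-2,4,6,10-tetramethylundeca-1,9-dien-4-yl]oxy}silane | C[C@H](CCC=C(C)C)C[C@@](O[Si](CC)(CC)CC)(C)CC(C)=C | intermediate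
6 | (4R,6S)-4,6-dimethyl-8-oxo-6-[(triethylsilyl)oxy]nonanal | C[C@H](CCC=O)C[C@@](O[Si](CC)(CC)CC)(C)CC(C)=O | intermediate
7 | (4E)-5-phenylpent-4-en-1-ol | OCCC/C=C/c1ccccc1 | starting material
8 | 1-phenyl-5-{[(4E)-5-phenylpent-4-en-1-yl]sulfanyl}-1H-tetrazole | C(CC/C=C/c1ccccc1)Sc1nnnn1-c1ccccc1 | intermediate
9 | 1-phenyl-5-{[(4E)-5-phenylpent-4-en-1-yl]sulfonyl}-1H-tetrazole | O=S(=O)(CCC/C=C/c1ccccc1)c1nnnn1-c1ccccc1 | intermediate
10 | potassium (4E)-5-phenyl-1-[(1-phenyl-1H-tetrazol-5-yl)sulfonyl]pent-4-en-1-ide | [K+].[CH-](CC/C=C/c1ccccc1)S(=O)(=O)c1nnnn1-c1ccccc1 | intermediate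
11 | (4S,6R,9E,13E)-4,6-dimethyl-14-phenyl-4-[(triethylsilyl)oxy]tetradeca-9,13-dien-2-one | C[C@H](CC/C=C/CC/C=C/c1ccccc1)C[C@@](O[Si](CC)(CC)CC)(C)CC(C)=O | intermediate
12 | triethyl{[(2S,4R,7E,11E)-2,4-dimethyl-1-[(2S)-2-methyloxiran-2-yl]-12-phenyldodeca-7,11-dien-2-yl]oxy}silane | C[C@H](CC/C=C/CC/C=C/c1ccccc1)C[C@@](O[Si](CC)(CC)CC)(C)C[C@@]1(C)CO1 | intermediate
13 | triethyl{[(2S,4R,7E,11E)-2,4-dimethyl-1-[(2R)-2-methyloxetan-2-yl]-12-phenyldodeca-7,11-dien-2-yl]oxy}silane | C[C@H](CC/C=C/CC/C=C/c1ccccc1)C[C@@](O[Si](CC)(CC)CC)(C)C[C@@]1(C)CCO1 | intermediate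
14 | (2S,4R,7E,11E)-2,4-dimethyl-1-[(2R)-2-methyloxetan-2-yl]-12-phenyldodeca-7,11-dien-2-ol | C[C@H](CC/C=C/CC/C=C/c1ccccc1)C[C@@](O)(C)C[C@@]1(C)CCO1 | intermediate
15 | (3S,5S,7R,10E,14E)-3-hydroperoxy-3,5,7-trimethyl-15-phenylpentadeca-10,14-diene-1,5-diol | C[C@H](CC/C=C/CC/C=C/c1ccccc1)C[C@@](O)(C)C[C@](C)(CCO)OO | intermediate
16 | 2-[(3S,5R)-3,5-dimethyl-5-[(2R,5E,9E)-2-methyl-10-phenyldeca-5,9-dien-1-yl]-1,2-dioxolan-3-yl]ethan-1-ol | C[C@H](CC/C=C/CC/C=C/c1ccccc1)C[C@]1(C)C[C@](C)(CCO)OO1 | intermediate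
17 | 2-[(3R,5R)-3,5-dimethyl-5-[(2R,5E,9E)-2-methyl-10-phenyldeca-5,9-dien-1-yl]-1,2-dioxolan-3-yl]acetaldehyde | C[C@H](CC/C=C/CC/C=C/c1ccccc1)C[C@]1(C)C[C@](C)(CC=O)OO1 | intermediate
18 | 2-[(3R,5R)-3,5-dimethyl-5-[(2R,5E,9E)-2-methyl-10-phenyldeca-5,9-dien-1-yl]-1,2-dioxolan-3-yl]acetic acid | C[C@H](CC/C=C/CC/C=C/c1ccccc1)C[C@]1(C)C[C@](C)(CC(=O)O)OO1 | target

**Step count and risks**

Total step count: 13. Longest linear sequence: 11 steps (steps 1–5 and 8–13).

Steps most likely to fail:

1. Step 12 (proposed new method). The tertiary C5 centre may ionise to a free cation before the hydroperoxide closes, which would erode the configuration at C5. The cation may also be captured by the primary hydroxyl (six-membered ether) or the chain alkene, or lose a proton. The fallback uses known chemistry, sets out from 11 and returns at 18; C5 is set by invertive perhydrolysis of an oxetane and C3 by peroxycarbenium substitution. Desilylation of 11 (HF·pyridine, THF) should give the β-hydroxy ketone F1, and NaBH4 reduction the 1,3-diol F2 (both carbinol epimers serve). Selective mesylation of the secondary hydroxyl gives the mesylate F3, which KOtBu closes to the 2,2,4-trisubstituted oxetane F4 with the C5–O bond untouched. Me3SiOTf-promoted perhydrolysis opens F4 at the tertiary carbon with inversion to the hydroperoxy alcohol F5, in which C5 has the configuration of the target. Oxidation of the secondary carbinol (Dess–Martin periodinane) and ring–chain tautomerism give the 1,2-dioxolan-3-ol F6, which is acetylated to the acetate F7. TiCl4-mediated substitution of F7 by the tert-butyldimethylsilyl ketene acetal of methyl acetate, through the peroxycarbenium ion, gives the methyl ester F8 together with its C3 epimer F9, to be separated by chromatography. LiOH hydrolysis of F8 gives 18.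

2. Step 9. Methylene transfer to the hindered ketone may be slow, the basic ylide may trigger β-elimination of the silyloxy group, and facial control next to the quaternary centre may be insufficient. The fallback sets out from 11 and returns at 13, with reagent control by a Sharpless asymmetric epoxidation. Horner–Wadsworth–Emmons olefination of 11 (triethyl phosphonoacetate, NaH) gives the (E)-enoate F10 after removal of the Z isomer, and i-Bu2AlH reduction the allylic alcohol F11. Epoxidation with Ti(OiPr)4, L-(+)-diethyl tartrate and t-BuOOH gives the epoxy alcohol F12, and NaAlH2(OCH2CH2OMe)2 opens it at the secondary carbon to the 1,3-diol F13. Tosylation of the primary hydroxyl gives the tosylate F14, which KOtBu closes to 13.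

3. Step 8. The sulfonyl carbanion or excess base may enolise or attack the methyl ketone, and E selectivity may be incomplete. The fallback sets out from 7 (with 6) and returns at 11, using an aldehyde-selective, E-selective Takai–Utimoto alkylidenation. Dess–Martin oxidation of 7 gives the aldehyde F15, hydrazine converts it to the hydrazone F16, and I2/Et3N gives the geminal diiodide F17. Treatment of 6 with F17 and CrCl2 in THF/DMF gives 11.

**Further compounds**

F1 | step 12 | (4S,6R,9E,13E)-4-hydroxy-4,6-dimethyl-14-phenyltetradeca-9,13-dien-2-one | C[C@H](CC/C=C/CC/C=C/c1ccccc1)C[C@@](O)(C)CC(C)=O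
F2 | step 12 | (4S,6R,9E,13E)-4,6-dimethyl-14-phenyltetradeca-9,13-diene-2,4-diol (C2 epimers) | C[C@H](CC/C=C/CC/C=C/c1ccccc1)C[C@@](O)(C)CC(C)O
F3 | step 12 | (4S,6R,9E,13E)-4-hydroxy-4,6-dimethyl-14-phenyltetradeca-9,13-dien-2-yl methanesulfonate | C[C@H](CC/C=C/CC/C=C/c1ccccc1)C[C@@](O)(C)CC(C)OS(C)(=O)=O
F4 | step 12 | (2S)-2,4-dimethyl-2-[(2R,5E,9E)-2-methyl-10-phenyldeca-5,9-dien-1-yl]oxetane (C4 epimers) | C[C@H](CC/C=C/CC/C=C/c1ccccc1)C[C@@]1(C)CC(C)O1
F5 | step 12 | (4R,6R,9E,13E)-4-hydroperoxy-4,6-dimethyl-14-phenyltetradeca-9,13-dien-2-ol | C[C@H](CC/C=C/CC/C=C/c1ccccc1)C[C@](OO)(C)CC(C)O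
F6 | step 12 | (5R)-3,5-dimethyl-5-[(2R,5E,9E)-2-methyl-10-phenyldeca-5,9-dien-1-yl]-1,2-dioxolan-3-ol | C[C@H](CC/C=C/CC/C=C/c1ccccc1)C[C@]1(C)CC(C)(O)OO1
F7 | step 12 | (5R)-3,5-dimethyl-5-[(2R,5E,9E)-2-methyl-10-phenyldeca-5,9-dien-1-yl]-1,2-dioxolan-3-yl acetate | C[C@H](CC/C=C/CC/C=C/c1ccccc1)C[C@]1(C)CC(C)(OC(C)=O)OO1
F8 | step 12 | methyl 2-[(3R,5R)-3,5-dimethyl-5-[(2R,5E,9E)-2-methyl-10-phenyldeca-5,9-dien-1-yl]-1,2-dioxolan-3-yl]acetate | C[C@H](CC/C=C/CC/C=C/c1ccccc1)C[C@]1(C)C[C@](C)(CC(=O)OC)OO1
F9 | step 12 | methyl 2-[(3S,5R)-3,5-dimethyl-5-[(2R,5E,9E)-2-methyl-10-phenyldeca-5,9-dien-1-yl]-1,2-dioxolan-3-yl]acetate | C[C@H](CC/C=C/CC/C=C/c1ccccc1)C[C@]1(C)C[C@@](C)(CC(=O)OC)OO1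
F10 | step 9 | ethyl (2E,5S,7R,10E,14E)-3,5,7-trimethyl-15-phenyl-5-[(triethylsilyl)oxy]pentadeca-2,10,14-trienoate | C[C@H](CC/C=C/CC/C=C/c1ccccc1)C[C@@](O[Si](CC)(CC)CC)(C)C/C(C)=C/C(=O)OCC
F11 | step 9 | (2E,5S,7R,10E,14E)-3,5,7-trimethyl-15-phenyl-5-[(triethylsilyl)oxy]pentadeca-2,10,14-trien-1-ol | C[C@H](CC/C=C/CC/C=C/c1ccccc1)C[C@@](O[Si](CC)(CC)CC)(C)C/C(C)=C/CO
F12 | step 9 | [(2S,3S)-3-[(2S,4R,7E,11E)-2,4-dimethyl-12-phenyl-2-[(triethylsilyl)oxy]dodeca-7,11-dien-1-yl]-3-methyloxiran-2-yl]methanol | C[C@H](CC/C=C/CC/C=C/c1ccccc1)C[C@@](O[Si](CC)(CC)CC)(C)C[C@]1(C)O[C@H]1CO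
F13 | step 9 | (3R,5S,7R,10E,14E)-3,5,7-trimethyl-15-phenyl-5-[(triethylsilyl)oxy]pentadeca-10,14-diene-1,3-diol | C[C@H](CC/C=C/CC/C=C/c1ccccc1)C[C@@](O[Si](CC)(CC)CC)(C)C[C@@](O)(C)CCO
F14 | step 9 | (3R,5S,7R,10E,14E)-3-hydroxy-3,5,7-trimethyl-15-phenyl-5-[(triethylsilyl)oxy]pentadeca-10,14-dien-1-yl 4-methylbenzenesulfonate | C[C@H](CC/C=C/CC/C=C/c1ccccc1)C[C@@](O[Si](CC)(CC)CC)(C)C[C@@](O)(C)CCOS(=O)(=O)c1ccc(C)cc1
F15 | step 8 | (4E)-5-phenylpent-4-enal | O=CCC/C=C/c1ccccc1
F16 | step 8 | (4E)-5-phenylpent-4-enal hydrazone | NN=CCC/C=C/c1ccccc1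
F17 | step 8 | [(1E)-5,5-diiodopent-1-en-1-yl]benzene | IC(I)CC/C=C/c1ccccc1
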